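**Strategy.** Atoms are numbered as in bisabolane: ring C1 (CH2), C2 (Cl), C3 (Me, OH), C4, C5, C6; side chain C7(=C14H2), C8–C11. Reading the C2–Cl/C3–OH pair as a masked C2=C3 olefin and C7 as a masked carboxyl carbon reveals a γ,δ-unsaturated acid, C7–C6–C1–C2=C3. The key step, an Ireland–Claisen rearrangement of a 2-deoxy-D-ribose-derived δ-lactone silyl ketene acetal, forms C1–C6, closes the cyclohexene ring, creates the C2=C3 olefin and relays the C3 carbinol configuration to C6, cis to the C4 and C5 oxygens. The precursor lactone joins C7 to C3 through oxygen and carries a vinyl group (C1=C2) and the C4/C5 acetonide.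

Key step: step 8

Remark: angeloyl = (Z)-2-methylbut-2-enoyl; descriptors given "in bisabolane numbering" use the locants above; the L-fructose-derived epoxidation ketone (ent-Shi ketone) and the chiral oxazoline–sulfonamide ligand are used as reagents and carry no compound number.

Step 1
Reactants: 1 2-deoxy-D-ribose
Product: 2 3,4-O-isopropylidene-2-deoxy-D-ribopyranose (anomer mixture)
Conditions: 2-methoxypropene, PPTS (cat.), EtOAc, 0 °C to rt
Reagents that add atoms: 2-methoxypropene, C=C(C)OC
Why: Acid-catalysed acetalisation with the enol ether should take the cis-3,4-diol of the pyranose form into a cis-fused dioxolane (acetonide formation) without touching a stereocenter.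

Step 2
Reactants: 2 3,4-O-isopropylidene-2-deoxy-D-ribopyranose
Product: 3 3,4-O-isopropylidene-2-deoxy-D-ribono-1,5-lactone
Conditions: TEMPO (cat.), PhI(OAc)2, CH2Cl2, rt
Reagents that add atoms: none
Why: Oxoammonium (TEMPO) oxidation of a lactol to the lactone is mild enough to leave the acetonide intact.

Step 3
Reactants: 3 3,4-O-isopropylidene-2-deoxy-D-ribono-1,5-lactone
Product: 4 N-methoxy-N-methyl-2-[(4S,5R)-5-(hydroxymethyl)-2,2-dimethyl-1,3-dioxolan-4-yl]acetamide
Conditions: MeNH(OMe)·HCl, AlMe3, CH2Cl2, 0 °C to rt
Reagents that add atoms: N,O-dimethylhydroxylamine hydrochloride, CNOC.Cl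
Why: Aluminium amide aminolysis of the lactone (Weinreb amide formation) should open the ring irreversibly, store C7 at the acid oxidation level and free the primary hydroxyl on the future C3.

Step 4
Reactants: 4 hydroxy Weinreb amide
Product: 5 N-methoxy-N-methyl-2-[(4S,5S)-5-formyl-2,2-dimethyl-1,3-dioxolan-4-yl]acetamide
Conditions: Dess–Martin periodinane, CH2Cl2, 0 °C to rt
Reagents that add atoms: none
Why: Dess–Martin oxidation gives the α-alkoxy aldehyde under neutral conditions, which should avoid epimerisation at C4.

Step 5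
Reactants: 5 aldehyde
Product: 6 N-methoxy-N-methyl-2-[(4S,5R)-5-(1-hydroxyprop-2-en-1-yl)-2,2-dimethyl-1,3-dioxolan-4-yl]acetamide (both carbinol epimers)
Conditions: CH2=CHMgBr, THF, −78 °C; then H2O
Reagents that add atoms: vinylmagnesium bromide, C=C[Mg]Br
Why: Grignard 1,2-addition to the aldehyde is much faster at −78 °C than attack on the Weinreb amide, and the new carbinol centre is erased in step 6, so both epimers are carried on.

Step 6
Reactants: 6 allylic alcohol
Product: 7 N-methoxy-N-methyl-2-[(4S,5S)-2,2-dimethyl-5-(prop-2-enoyl)-1,3-dioxolan-4-yl]acetamide (vinyl ketone)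
Conditions: Dess–Martin periodinane, CH2Cl2, 0 °C
Reagents that add atoms: none
Why: Base-free Dess–Martin oxidation of the allylic alcohol should give the α-alkoxy vinyl ketone without β-elimination or conjugate addition.

Step 7
Reactants: 7 vinyl ketone
Product: 9 δ-lactone (3aS,4R,7aS)-4-ethenyl-2,2,4-trimethyltetrahydro-4H-[1,3]dioxolo[4,5-c]pyran-6-one (bisabolane 3R,4S,5S; vinyl trans to both acetonide oxygens), via carbinol amide 8 (not isolated)
Conditions: MeMgBr, CH2Cl2/Et2O, −78 °C; H2O; then PPTS (cat.), PhMe, 60 °C
Reagents that add atoms: methylmagnesium bromide, C[Mg]Br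
Why: Chelation-controlled (Cram chelate) 1,2-addition, with magnesium bridging the ketone oxygen and O4 and methyl entering anti to the C5 branch, should set C3 as R, after which the tertiary alcohol lactonises onto the Weinreb amide under mild acid.

Step 8
Reactants: 9 δ-lactone
Product: 12 (1S,2S,3R)-2,3-(isopropylidenedioxy)-4-methylcyclohex-4-ene-1-carboxylic acid (all-cis; bisabolane 4R,5S,6S), via silyl ketene acetal 10 (not isolated), via trimethylsilyl ester 11 (not isolated)
Conditions: LiN(SiMe3)2, Me3SiCl, THF, −78 °C; PhMe, 100 °C; then H2O (citric acid)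
Reagents that add atoms: none
Why: Deprotonation at C6 (the only enolisable position) and in situ O-silylation give the cyclic silyl ketene acetal 10, which on heating undergoes the [3,3]-sigmatropic Ireland–Claisen shift (C3–O broken, C1–C6 formed) and is hydrolysed to acid 12 on work-up. The closest known reaction type is the ester-enolate Claisen rearrangement of lactone silyl ketene acetals that carry an alkenyl group on the carbinol carbon, which reorganises a lactone into a carbocycle. The cyclohexene ring is closed pericyclically through the six-atom array C6=C7–O–C3–C2=C1, and because C7–O–C3 lie in the lactone ring the transition state must be boat-like. The new stereocenter C6 is set by suprafacial 1,3-chirality transfer from C3: the vinyl group lies on the lactone face opposite O4 and O5, so C1 bonds to that face of C6 and the carboxyl group ends up cis to both oxygens. The step needs silyl trapping to outrun β-elimination of the C5 alkoxide from the enolate, which the internal Me3SiCl quench at −78 °C and the poor leaving-group ability of the ring-fused acetonide oxygen should secure, and no E/Z issue arises because the ketene acetal geometry is fixed by the ring. The C3 stereocenter is consumed here and rebuilt in step 15.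

Step 9
Reactants: 12 cyclohexene acid
Product: 13 1-[(1S,2S,3R)-2,3-(isopropylidenedioxy)-4-methylcyclohex-4-en-1-yl]ethanone (methyl ketone)
Conditions: MeLi (2.5 equiv), THF, −78 to 0 °C; then H2O
Reagents that add atoms: methyllithium, [Li]C
Why: Methyllithium adds once to the lithium carboxylate to give a dilithio gem-diolate that collapses to the ketone only on work-up (ketone synthesis from a carboxylic acid and an organolithium), so C6 is not enolised.

Step 10
Reactants: 13 methyl ketone
Product: 14 1-[(1S,2S,3R)-2,3-(isopropylidenedioxy)-4-methylcyclohex-4-en-1-yl]ethenyl trifluoromethanesulfonate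
Conditions: KN(SiMe3)2, PhNTf2, THF, −78 °C
Reagents that add atoms: N-phenylbis(trifluoromethanesulfonimide), O=S(=O)(N(c1ccccc1)S(=O)(=O)C(F)(F)F)C(F)(F)F
Why: Kinetic deprotonation at the methyl group, which avoids the C6 enolate that could expel O5, followed by O-triflation should give the 1,1-disubstituted enol triflate that carries C7=C14.

Step 11
Reactants: 15 4-methylpent-3-en-1-ol
Product: 16 4-methylpent-3-enal
Conditions: Dess–Martin periodinane, pyridine, CH2Cl2, 0 °C (used crude)
Reagents that add atoms: none
Why: Buffered Dess–Martin oxidation should give the β,γ-unsaturated aldehyde without migration of the double bond into conjugation.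

Step 12
Reactants: 14 enol triflate; 16 4-methylpent-3-enal
Product: 17 (4R,5S,6R,8S)-4,5-O-isopropylidene-bisabola-2,7(14),10-triene-4,5,8-triol (free C8–OH; bisabolane numbering)
Conditions: CrCl2, NiCl2 (cat.), chiral oxazoline–sulfonamide ligand, Et3N, THF, rt
Reagents that add atoms: none
Why: Nozaki–Hiyama–Kishi coupling (NiCl2-catalysed activation of the enol triflate, transmetalation to trivalent chromium, carbonyl addition) forms C7–C8 chemoselectively, and the chiral ligand on chromium, in the antipode chosen for 8S, controls the aldehyde face.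

Step 13
Reactants: 17 allylic alcohol
Product: 18 8-O-angeloyl derivative of 17 (4R,5S,6R,8S)
Conditions: angelic acid, 2,4,6-trichlorobenzoyl chloride, Et3N, PhMe, rt; then 17, 75 °C
Reagents that add atoms: angelic acid, C/C=C(/C)C(=O)O
Why: Yamaguchi esterification through the mixed anhydride acylates the only free hydroxyl without the nucleophilic catalysis that isomerises angelates to tiglates.

Step 14
Reactants: 18 acetonide angelate
Product: 19 8-O-angeloyl-(4R,5S,6R,8S)-bisabola-2,7(14),10-triene-4,5,8-triol (cis-4,5-diol)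
Conditions: AcOH/H2O (4:1), 40 °C
Reagents that add atoms: none
Why: Mild aqueous acid hydrolyses the cis-fused acetonide while the allylic ester and the three olefins should be stable.

Step 15
Reactants: 19 diol
Product: 20 8-O-angeloyl-(2R,3S,4S,5S,6R,8S)-2,3-epoxybisabola-7(14),10-diene-4,5,8-triol (epoxide cis to O4 and O5)
Conditions: VO(acac)2 (cat.), t-BuOOH, CH2Cl2, 0 °C
Reagents that add atoms: tert-butyl hydroperoxide, CC(C)(C)OO
Why: Hydroxyl-directed epoxidation through the vanadate ester of the allylic C4–OH delivers oxygen to C2=C3 syn to O4, setting C2 and C3, while the olefins without a free allylic hydroxyl stay untouched.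

Step 16
Reactants: 20 epoxy diol
Product: 21 8-O-angeloyl-(2S,3S,4S,5S,6R,8S)-2-chlorobisabola-7(14),10-diene-3,4,5,8-tetrol (free 3-, 4- and 5-OH)
Conditions: ClTi(OiPr)3, CH2Cl2, −20 to 0 °C
Reagents that add atoms: chlorotitanium triisopropoxide, CC(C)O[Ti](Cl)(OC(C)C)OC(C)C
Why: Titanium chelation between O4 and the epoxide oxygen activates the epoxy alcohol, and chloride attacks the distal, less substituted C2 with inversion in the trans-diaxial (Fürst–Plattner) mode, giving C2–Cl anti to C3–OH.

Step 17
Reactants: 21 chlorohydrin triol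
Product: 22 4,8-di-O-angeloyl-(2S,3S,4S,5S,6R,8S)-2-chlorobisabola-7(14),10-diene-3,4,5,8-tetrol (free 3- and 5-OH)
Conditions: Bu2SnO, PhMe, 80 °C; then angelic 2,4,6-trichlorobenzoic anhydride (from angelic acid, 2,4,6-trichlorobenzoyl chloride, Et3N), PhMe, rt
Reagents that add atoms: angelic acid, C/C=C(/C)C(=O)O
Why: A dibutylstannylene acetal across either cis-diol pair raises the nucleophilicity of the equatorial oxygen O4, so acylation should occur at C4 and leave the axial C5–OH and the tertiary C3–OH free (regioselective acylation via a stannylene acetal).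

Step 18
Reactants: 22 bis-angelate
Product: 23 5-O-acetyl-4,8-di-O-angeloyl-(2S,3S,4S,5S,6R,8S)-2-chlorobisabola-7(14),10-diene-3,4,5,8-tetrol
Conditions: Ac2O, pyridine, DMAP (cat.), CH2Cl2, rt
Reagents that add atoms: acetic anhydride, CC(=O)OC(C)=O
Why: DMAP-catalysed acetylation esterifies the remaining secondary axial C5–OH, whereas the tertiary C3–OH is too hindered to react.

Step 19
Reactants: 23 des-epoxy precursor
Product: 24 target, (2S,3S,4S,5S,6R,8S,10S)-5-acetoxy-4,8-bis(angeloyloxy)-2-chloro-10,11-epoxybisabol-7(14)-en-3-ol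
Conditions: ent-Shi ketone (3 equiv), Oxone (KHSO5), NaHCO3, MeCN/aq. Na2EDTA, 0 °C, pH 7–8
Reagents that add atoms: potassium peroxymonosulfate (Oxone), [K+].[O-]S(=O)(=O)OO
Why: Shi epoxidation with the chiral dioxirane should select the electron-rich trisubstituted C10=C11 olefin over the 1,1-disubstituted and ester-conjugated olefins, the L-fructose-derived ketone should give 10S through the spiro transition state, and pH 7–8 is chosen to keep the chlorohydrin from closing.

**Compound list**

1 | 2-deoxy-D-ribose | O=CC[C@H](O)[C@H](O)CO | starting material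
2 | 3,4-O-isopropylidene-2-deoxy-D-ribopyranose | OC1C[C@@H]2OC(C)(C)O[C@@H]2CO1 | intermediate
3 | 3,4-O-isopropylidene-2-deoxy-D-ribono-1,5-lactone | O=C1C[C@@H]2OC(C)(C)O[C@@H]2CO1 | intermediate
4 | hydroxy Weinreb amide | CON(C)C(=O)C[C@@H]1OC(C)(C)O[C@@H]1CO | intermediate
5 | aldehyde Weinreb amide | CON(C)C(=O)C[C@@H]1OC(C)(C)O[C@@H]1C=O | intermediate
6 | allylic alcohol (carbinol epimers) | CON(C)C(=O)C[C@@H]1OC(C)(C)O[C@@H]1C(O)C=C | intermediate
7 | vinyl ketone | CON(C)C(=O)C[C@@H]1OC(C)(C)O[C@@H]1C(=O)C=C | intermediate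
8 | tertiary carbinol amide (not isolated) | CON(C)C(=O)C[C@@H]1OC(C)(C)O[C@@H]1[C@](C)(O)C=C | intermediate
9 | δ-lactone with methyl/vinyl carbinol carbon | C=C[C@@]1(C)OC(=O)C[C@@H]2OC(C)(C)O[C@H]12 | intermediate
10 | trimethylsilyl ketene acetal of 9 (not isolated) | C=C[C@@]1(C)OC(O[Si](C)(C)C)=C[C@@H]2OC(C)(C)O[C@H]12 | intermediate
11 | trimethylsilyl ester of 12 (not isolated) | C[Si](C)(C)OC(=O)[C@H]1CC=C(C)[C@H]2OC(C)(C)O[C@@H]12 | intermediate
12 | all-cis cyclohexene acid | OC(=O)[C@H]1CC=C(C)[C@H]2OC(C)(C)O[C@@H]12 | intermediate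
13 | methyl ketone | CC(=O)[C@H]1CC=C(C)[C@H]2OC(C)(C)O[C@@H]12 | intermediate
14 | enol triflate | C=C(OS(=O)(=O)C(F)(F)F)[C@H]1CC=C(C)[C@H]2OC(C)(C)O[C@@H]12 | intermediate
15 | 4-methylpent-3-en-1-ol | CC(C)=CCCO | starting material
16 | 4-methylpent-3-enal | CC(C)=CCC=O | intermediate
17 | (8S)-allylic alcohol, acetonide | C=C([C@H](CC=C(C)C)O)[C@H]1CC=C(C)[C@H]2OC(C)(C)O[C@@H]12 | intermediate
18 | 8-O-angelate, acetonide | C=C([C@H](CC=C(C)C)OC(=O)/C(C)=C\C)[C@H]1CC=C(C)[C@H]2OC(C)(C)O[C@@H]12 | intermediate
19 | 8-O-angelate cis-4,5-diol | C=C([C@H](CC=C(C)C)OC(=O)/C(C)=C\C)[C@H]1CC=C(C)[C@@H](O)[C@H]1O | intermediate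
20 | 2,3-epoxy diol | C=C([C@H](CC=C(C)C)OC(=O)/C(C)=C\C)[C@H]1C[C@H]2O[C@@]2(C)[C@@H](O)[C@H]1O | intermediate
21 | chlorohydrin triol | C=C([C@H](CC=C(C)C)OC(=O)/C(C)=C\C)[C@H]1C[C@H](Cl)[C@@](C)(O)[C@@H](O)[C@H]1O | intermediate
22 | 4,8-bis-angelate, 5-OH | C=C([C@H](CC=C(C)C)OC(=O)/C(C)=C\C)[C@H]1C[C@H](Cl)[C@@](C)(O)[C@@H](OC(=O)/C(C)=C\C)[C@H]1O | intermediate
23 | 5-acetate 4,8-bis-angelate (10,11-olefin) | C=C([C@H](CC=C(C)C)OC(=O)/C(C)=C\C)[C@H]1C[C@H](Cl)[C@@](C)(O)[C@@H](OC(=O)/C(C)=C\C)[C@H]1OC(C)=O | intermediate
24 | CNP0313121.1 | C=C([C@H](C[C@@H]1OC1(C)C)OC(=O)/C(C)=C\C)[C@H]1C[C@H](Cl)[C@@](C)(O)[C@@H](OC(=O)/C(C)=C\C)[C@H]1OC(C)=O | target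

**Step count.** Total: 19 steps. Longest linear sequence: 18 steps (steps 1–10 and 12–19); step 11 prepares the aldehyde partner.

**Steps most likely to fail**

Step 8 (key step). The lactone enolate may expel the C5 alkoxide before it is silylated, or the ketene acetal may decompose before the boat-like rearrangement takes place. The fallback avoids an ester enolate. It sets out from 9: addition of MeLi at −78 °C gives the methyl lactol F1, and dehydration (PPTS, PhMe, reflux, water removal) gives the endocyclic enol ether F2. Thermolysis of F2 (PhMe, 170 °C, sealed tube) is the enol-ether Claisen rearrangement through the same boat array and with the same chirality transfer. It delivers methyl ketone 13 directly, where the fallback rejoins the route, so steps 8 and 9 are bypassed.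

Step 12. Facial control at the aldehyde may be poor, giving both C8 epimers, and the β,γ-unsaturated aldehyde may isomerise during the coupling. The fallback sets out from 14 and 16: a ligand-free coupling (CrCl2, NiCl2 cat., DMF) gives the C8-epimeric alcohols F3, and Dess–Martin oxidation gives the enone F4. Reagent-controlled CBS reduction ((R)-methyl oxazaborolidine, catecholborane, PhMe, −78 °C) then sets 8S and returns to 17.

Step 19. Under the buffered oxidation the trans-diaxial chlorohydrin may close back to the 2,3-epoxide, and catalyst control at C10 may be incomplete at the low pH. The fallback changes the order of events and sets out from 20, before any chlorohydrin exists. Shi epoxidation under the usual catalytic conditions (ent-Shi ketone, Oxone, K2CO3, pH about 10) gives the bis-epoxide diol F5. Chelation-directed opening with ClTi(OiPr)3 at −20 °C, where only the ring epoxide has a neighbouring hydroxyl, gives the chlorohydrin triol F6. Stannylene-mediated angeloylation as in step 17 gives the 4,8-bis-angelate F7, and acetylation as in step 18 comes back to the route at 24.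

Further compounds
F1 | step 8 | methyl lactol from 9 (hemiketal, anomer mixture) | C=C[C@@]1(C)OC(C)(O)C[C@@H]2OC(C)(C)O[C@H]12
F2 | step 8 | endocyclic enol ether (6-methyl-2-vinyl-dihydropyran, acetonide) | C=C[C@@]1(C)OC(C)=C[C@@H]2OC(C)(C)O[C@H]12
F3 | step 12 | C8-epimeric allylic alcohols, acetonide | C=C(C(O)CC=C(C)C)[C@H]1CC=C(C)[C@H]2OC(C)(C)O[C@@H]12
F4 | step 12 | C8 enone, acetonide | C=C(C(=O)CC=C(C)C)[C@H]1CC=C(C)[C@H]2OC(C)(C)O[C@@H]12
F5 | step 19 | 2,3:10,11-bis-epoxide 4,5-diol 8-angelate | C=C([C@H](C[C@@H]1OC1(C)C)OC(=O)/C(C)=C\C)[C@H]1C[C@H]2O[C@@]2(C)[C@@H](O)[C@H]1O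
F6 | step 19 | 10,11-epoxy chlorohydrin triol 8-angelate | C=C([C@H](C[C@@H]1OC1(C)C)OC(=O)/C(C)=C\C)[C@H]1C[C@H](Cl)[C@@](C)(O)[C@@H](O)[C@H]1O
F7 | step 19 | 10,11-epoxy 4,8-bis-angelate, 5-OH | C=C([C@H](C[C@@H]1OC1(C)C)OC(=O)/C(C)=C\C)[C@H]1C[C@H](Cl)[C@@](C)(O)[C@@H](OC(=O)/C(C)=C\C)[C@H]1O
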